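**Retrosynthetic overview**
1. The target comes from a Horner–Wadsworth–Emmons methylenation of a phosphonate that already holds every ring and stereocentre; the phosphonate masks the upper α-methylene lactone during the union.
2. Ring C (bonds C5–C13′, C11′–C3, C2–C1) and the C1 carbinol come from a three-component union. The partners are an upper enol silane (C5 nucleophile, C1 carbonyl), the lower α-methylene lactone (C13′/C11′) and (E)-4-nitrobut-3-en-2-one (C2–C3–acetyl); the sequence is Michael, Michael, nitro-aldol, loss of HNO2.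
3. Both cycloheptane rings come from a one-carbon ring expansion (Me3SiCHN2, Sc(OTf)3) of lactone-fused 2-methylcyclohexanones. The 1,2-shift inserts C5 and delivers a regiodefined C1=C5 enol silane, used directly for the upper half and through its triflate (side chain by B-alkyl Suzuki coupling) for the lower half.
4. In the given structure the C7/C8/C10 triad of the lower half is the mirror image of that of the upper half. Both six-membered ketones therefore come from one racemic α′-alkylated 3-methylcyclohexenone by dynamic kinetic asymmetric hydrogenation with either catalyst hand, then phosphorylation, allylic oxidation and hydrogenation.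
5. Order of ring formation: cyclohexene (bought) → cis-γ-lactone → cycloheptane by expansion (each half) → ring C with spiro centre and carbinol (union) → exocyclic methylene last.

Labels: xanthanolide numbering for the upper unit (C1 carbinol, C5, C6, C7, C8–O, C9, C10–CH3, lactone C11–C13, enone chain C2–C4/C15); primed labels for the lower unit.

Assumption: the hand of the ruthenium catalyst in steps 2 and 7 is assigned by analogy with 2-alkylcyclohexanones; if the sense is the opposite, the two catalysts are exchanged.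

**Step 1**
Reactants: 1 3-methylcyclohex-2-en-1-one; 2 methyl bromoacetate
Product: 3 methyl 2-(4-methyl-2-oxocyclohex-3-en-1-yl)acetate (racemic)
Conditions: LiN(i-Pr)2 (1.05 equiv), THF, −78 °C; then 2, DMPU, −78 → −20 °C
Reagents that add atoms: none
Why: kinetic α′-deprotonation gives the cross-conjugated enolate, whose SN2 alkylation (enolate alkylation) forms the future C7–C11 bond; the new centre is racemic and is set in steps 2 and 7.

**Step 2**
Reactants: 3 methyl 2-(4-methyl-2-oxocyclohex-3-en-1-yl)acetate (racemic)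
Product: 5 (3aR,7aS)-6-methyl-3a,4,5,7a-tetrahydro-1-benzofuran-2(3H)-one, via cis-hydroxy ester 4 (not isolated)
Conditions: RuCl2[(S)-xylbinap][(S)-daipen] (0.5 mol %), KOt-Bu (20 mol %), i-PrOH, H2 (10 atm), 25 °C; then TsOH·H2O (5 mol %), CH2Cl2, 23 °C
Reagents that add atoms: none
Why: Noyori carbonyl-selective asymmetric hydrogenation under dynamic kinetic resolution, in which KOt-Bu racemises the α′-centre through the enolate while the chiral ruthenium hydride reduces one enantiomer anti to the side chain, fixing C7 and C8 as a cis pair that lactonises.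

**Step 3**
Reactants: 5 (3aR,7aS)-6-methyl-3a,4,5,7a-tetrahydro-1-benzofuran-2(3H)-one
Product: 7 diethyl [(3R,3aS,7aR)-6-methyl-2-oxo-2,3,3a,4,5,7a-hexahydro-1-benzofuran-3-yl]phosphonate, via enol phosphate 6 (not isolated)
Conditions: LiN(i-Pr)2 (1.1 equiv), THF, −78 °C; ClP(O)(OEt)2 (1.1 equiv); LiN(i-Pr)2 (1.2 equiv), −78 → 0 °C; AcOH
Reagents that add atoms: diethyl chlorophosphate, CCOP(=O)(Cl)OCC
Why: O-phosphorylation of the lactone enolate and base-induced 1,3-phosphorus shift (enol phosphate–phosphonate rearrangement) give the α-phosphono lactone, a latent α-methylene group, with phosphorus settling on the convex face of the labile C11 centre.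

**Step 4**
Reactants: 7 diethyl [(3R,3aS,7aR)-6-methyl-2-oxo-2,3,3a,4,5,7a-hexahydro-1-benzofuran-3-yl]phosphonate
Product: 8 diethyl [(3R,3aS,7aR)-6-methyl-2,5-dioxo-2,3,3a,4,5,7a-hexahydro-1-benzofuran-3-yl]phosphonate
Conditions: Rh2(cap)4 (1 mol %), t-BuOOH (70% in H2O, 5 equiv), ClCH2CH2Cl, 40 °C
Reagents that add atoms: tert-butyl hydroperoxide, CC(C)(C)OO
Why: radical allylic oxidation by tert-butylperoxyl converts the only allylic CH2 (the other allylic carbon carries the lactone oxygen) into the enone carbonyl, the future C1.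

**Step 5**
Reactants: 8 diethyl [(3R,3aS,7aR)-6-methyl-2,5-dioxo-2,3,3a,4,5,7a-hexahydro-1-benzofuran-3-yl]phosphonate
Product: 9 diethyl [(3R,3aS,6S,7aR)-6-methyl-2,5-dioxooctahydro-1-benzofuran-3-yl]phosphonate
Conditions: H2 (1 atm), 5% Rh/Al2O3, EtOAc, 23 °C
Reagents that add atoms: none
Why: heterogeneous catalytic hydrogenation adds hydrogen to the convex face of the cis-fused bicycle (the face of the ring-fusion hydrogens, anti to the allylic lactone oxygen), so the C10 methyl ends cis to the lactone oxygen (6S).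

**Step 6**
Reactants: 9 diethyl [(3R,3aS,6S,7aR)-6-methyl-2,5-dioxooctahydro-1-benzofuran-3-yl]phosphonate
Product: 11 diethyl [(3R,3aS,7S,8aR)-7-methyl-2-oxo-6-[(trimethylsilyl)oxy]-3,3a,4,7,8,8a-hexahydro-2H-cyclohepta[b]furan-3-yl]phosphonate, via α-silyl ketone 10 (not isolated)
Conditions: Me3SiCHN2 (1.5 equiv), Sc(OTf)3 (10 mol %), CH2Cl2, −20 → 23 °C
Reagents that add atoms: (trimethylsilyl)diazomethane, C[Si](C)(C)C=[N+]=[N-]
Why: Lewis-acid-catalysed diazoalkane homologation (Tiffeneau–Demjanov-type 1,2-shift) in which the less substituted α-CH2 migrates to insert C5, followed by 1,3-Brook shift of the α-silyl ketone to the C1=C5 enol silane, formed away from C10 without touching its configuration.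

**Step 7**
Reactants: 3 methyl 2-(4-methyl-2-oxocyclohex-3-en-1-yl)acetate (racemic)
Product: 13 (3aS,7aR)-6-methyl-3a,4,5,7a-tetrahydro-1-benzofuran-2(3H)-one, via cis-hydroxy ester 12 (not isolated)
Conditions: RuCl2[(R)-xylbinap][(R)-daipen] (0.5 mol %), KOt-Bu (20 mol %), i-PrOH, H2 (10 atm), 25 °C; then TsOH·H2O (5 mol %), CH2Cl2, 23 °C
Reagents that add atoms: none
Why: the same Noyori hydrogenation with dynamic kinetic resolution as in step 2, run with the mirror-image catalyst to give the mirror-image cis-lactone for the lower half.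

**Step 8**
Reactants: 13 (3aS,7aR)-6-methyl-3a,4,5,7a-tetrahydro-1-benzofuran-2(3H)-one
Product: 15 diethyl [(3S,3aR,7aS)-6-methyl-2-oxo-2,3,3a,4,5,7a-hexahydro-1-benzofuran-3-yl]phosphonate, via enol phosphate 14 (not isolated)
Conditions: LiN(i-Pr)2 (1.1 equiv), THF, −78 °C; ClP(O)(OEt)2 (1.1 equiv); LiN(i-Pr)2 (1.2 equiv), −78 → 0 °C; AcOH
Reagents that add atoms: diethyl chlorophosphate, CCOP(=O)(Cl)OCC
Why: enol phosphate–phosphonate rearrangement as in step 3, in the mirror-image series.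

**Step 9**
Reactants: 15 diethyl [(3S,3aR,7aS)-6-methyl-2-oxo-2,3,3a,4,5,7a-hexahydro-1-benzofuran-3-yl]phosphonate
Product: 16 diethyl [(3S,3aR,7aS)-6-methyl-2,5-dioxo-2,3,3a,4,5,7a-hexahydro-1-benzofuran-3-yl]phosphonate
Conditions: Rh2(cap)4 (1 mol %), t-BuOOH (70% in H2O, 5 equiv), ClCH2CH2Cl, 40 °C
Reagents that add atoms: tert-butyl hydroperoxide, CC(C)(C)OO
Why: radical allylic oxidation of the single allylic CH2 to the enone, as in step 4.

**Step 10**
Reactants: 16 diethyl [(3S,3aR,7aS)-6-methyl-2,5-dioxo-2,3,3a,4,5,7a-hexahydro-1-benzofuran-3-yl]phosphonate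
Product: 17 diethyl [(3S,3aR,6R,7aS)-6-methyl-2,5-dioxooctahydro-1-benzofuran-3-yl]phosphonate
Conditions: H2 (1 atm), 5% Rh/Al2O3, EtOAc, 23 °C
Reagents that add atoms: none
Why: convex-face catalytic hydrogenation as in step 5 sets C10′ (6R) cis to the lactone oxygen.

**Step 11**
Reactants: 17 diethyl [(3S,3aR,6R,7aS)-6-methyl-2,5-dioxooctahydro-1-benzofuran-3-yl]phosphonate
Product: 19 diethyl [(3S,3aR,7R,8aS)-7-methyl-2-oxo-6-[(trimethylsilyl)oxy]-3,3a,4,7,8,8a-hexahydro-2H-cyclohepta[b]furan-3-yl]phosphonate, via α-silyl ketone 18 (not isolated)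
Conditions: Me3SiCHN2 (1.5 equiv), Sc(OTf)3 (10 mol %), CH2Cl2, −20 → 23 °C
Reagents that add atoms: (trimethylsilyl)diazomethane, C[Si](C)(C)C=[N+]=[N-]
Why: the same diazoalkane ring expansion and 1,3-Brook shift as in step 6, giving the seven-membered enol silane of the lower half.

**Step 12**
Reactants: 19 diethyl [(3S,3aR,7R,8aS)-7-methyl-2-oxo-6-[(trimethylsilyl)oxy]-3,3a,4,7,8,8a-hexahydro-2H-cyclohepta[b]furan-3-yl]phosphonate
Product: 20 (3S,3aR,7R,8aS)-3-(diethoxyphosphoryl)-7-methyl-2-oxo-3,3a,4,7,8,8a-hexahydro-2H-cyclohepta[b]furan-6-yl trifluoromethanesulfonate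
Conditions: CsF (2 equiv), PhNTf2 (1.3 equiv), MeOCH2CH2OMe, 23 °C
Reagents that add atoms: N-phenylbis(trifluoromethanesulfonimide), O=S(=O)(N(c1ccccc1)S(=O)(=O)C(F)(F)F)C(F)(F)F
Why: fluoride cleaves the O–Si bond and the enolate is O-sulfonylated (enol triflate formation) with the enol regiochemistry from the ring expansion retained.

**Step 13**
Reactants: 20 (3S,3aR,7R,8aS)-3-(diethoxyphosphoryl)-7-methyl-2-oxo-3,3a,4,7,8,8a-hexahydro-2H-cyclohepta[b]furan-6-yl trifluoromethanesulfonate; 21 2-methyl-2-vinyl-1,3-dioxolane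
Product: 24 diethyl [(3S,3aR,7R,8aS)-7-methyl-2-oxo-6-(3-oxobutyl)-3,3a,4,7,8,8a-hexahydro-2H-cyclohepta[b]furan-3-yl]phosphonate, via alkylborane 22 (not isolated), via dioxolane 23 (not isolated)
Conditions: 21, 9-BBN-H, THF, 0 → 23 °C; then 20, Pd(dppf)Cl2 (5 mol %), AsPh3 (5 mol %), Cs2CO3 (3 equiv), DMF–H2O, 50 °C; then 1 M HCl, THF, 23 °C
Reagents that add atoms: water, O
Why: anti-Markovnikov hydroboration and B-alkyl Suzuki–Miyaura coupling with the enol triflate form the C1′–C2′ bond, and aqueous acid hydrolyses the dioxolane to the methyl ketone.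

**Step 14**
Reactants: 24 diethyl [(3S,3aR,7R,8aS)-7-methyl-2-oxo-6-(3-oxobutyl)-3,3a,4,7,8,8a-hexahydro-2H-cyclohepta[b]furan-3-yl]phosphonate
Product: 25 (3aS,7R,8aS)-7-methyl-3-methylidene-6-(3-oxobutyl)-3,3a,4,7,8,8a-hexahydro-2H-cyclohepta[b]furan-2-one
Conditions: HCHO (37% aq., 5 equiv), K2CO3 (2.5 equiv), THF, 0 → 23 °C
Reagents that add atoms: formaldehyde, C=O
Why: Horner–Wadsworth–Emmons olefination of the acidic phosphonate with formaldehyde gives the α-methylene lactone under conditions too mild to enolise the ketone.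

**Step 15**
Reactants: 26 nitromethane; 27 methylglyoxal (40% aq.)
Product: 28 3-hydroxy-4-nitrobutan-2-one (racemic)
Conditions: Et3N (10 mol %), THF–H2O, 0 °C
Reagents that add atoms: none
Why: nitro-aldol (Henry) addition of the nitronate to the aldehyde carbon, the more electrophilic carbonyl of methylglyoxal.

**Step 16**
Reactants: 28 3-hydroxy-4-nitrobutan-2-one (racemic)
Product: 30 (E)-4-nitrobut-3-en-2-one, via mesylate 29 (not isolated)
Conditions: MeSO2Cl (1.1 equiv), Et3N (2.2 equiv), CH2Cl2, −30 → 0 °C; used at once as a solution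
Reagents that add atoms: none
Why: mesylation and E1cB elimination (dehydration of a β-nitro alcohol) give the thermodynamically preferred (E)-nitroalkene.

**Step 17**
Reactants: 11 diethyl [(3R,3aS,7S,8aR)-7-methyl-2-oxo-6-[(trimethylsilyl)oxy]-3,3a,4,7,8,8a-hexahydro-2H-cyclohepta[b]furan-3-yl]phosphonate; 25 (3aS,7R,8aS)-7-methyl-3-methylidene-6-(3-oxobutyl)-3,3a,4,7,8,8a-hexahydro-2H-cyclohepta[b]furan-2-one; 30 (E)-4-nitrobut-3-en-2-one
Product: 34 phosphonate precursor of the target (the target with H and P(O)(OEt)2 on upper C11 in place of =CH2), via silyl ketene acetal 31 (not isolated), via silyl nitronate 32 (not isolated), via nitro alcohol 33 (not isolated)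
Conditions: Me3SiNTf2 (20 mol %), CH2Cl2, −78 °C (11 + 25); then 30 (1.3 equiv), −78 → −40 °C; then Bu4N[Ph3SiF2] (1.3 equiv), THF, −78 °C; then DBU (20 mol %), −78 → 0 °C
Reagents that add atoms: none
Why: Proposed new method: a one-pot (2+2+2) annulation in which (a) enol silane carbon C5 of 11 adds to the silyl-activated exocyclic methylene of 25 on the face opposite the cis-fused lactone and the C10 methyl (Mukaiyama–Michael, sets 5R) to give ketone/silyl ketene acetal 31, (b) ketene acetal carbon C11′ adds from the convex face of the lower bicycle to the carbon of 30 that is β to the nitro group, the acetyl-bearing one (sets 11′R, gives silyl nitronate 32), (c) fluoride frees the nitronate, which closes ring C onto the C1 ketone in a cis-fused nitro-aldol (Henry) reaction (sets 1S, gives 33), and (d) E1cB loss of nitrite from the β-nitro ketone leaves the C2=C3 enone, so the nitroenone serves as an acetylacetylene equivalent of reversed polarity and the tertiary C1–OH comes straight from the ring-expansion carbonyl; each event has precedent (enol silane additions to acrylates, silyl ketene acetal additions to nitroalkenes, Michael–Henry cyclohexanol formation, nitrous acid elimination from β-nitro ketones) and the closest known reaction type is the three-component Michael–Michael–ring-closure annulation of a ketone enolate with two acceptors, but this sequence with a β-nitroenone and nitrite loss has not been shown.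

**Step 18**
Reactants: 34 phosphonate precursor of the target
Product: 35 CNP0195550.3 (target)
Conditions: HCHO (37% aq., 5 equiv), K2CO3 (2.5 equiv), THF, 0 °C
Reagents that add atoms: formaldehyde, C=O
Why: Horner–Wadsworth–Emmons methylenation of the last phosphonate, whose C–H is far more acidic than any ketone α-C–H, so K2CO3 leaves the enone, carbinol and spiro lactone untouched.

**Compound list**
1 | 3-methylcyclohex-2-en-1-one | CC1=CC(=O)CCC1 | starting material
2 | methyl bromoacetate | COC(=O)CBr | starting material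
3 | methyl 2-(4-methyl-2-oxocyclohex-3-en-1-yl)acetate (racemic) | COC(=O)CC1CCC(C)=CC1=O | intermediate
4 | methyl 2-[(1R,2S)-2-hydroxy-4-methylcyclohex-3-en-1-yl]acetate | COC(=O)C[C@H]1CCC(C)=C[C@H]1O | intermediate
5 | (3aR,7aS)-6-methyl-3a,4,5,7a-tetrahydro-1-benzofuran-2(3H)-one | C1C(=O)O[C@@H]2C=C(C)CC[C@H]12 | intermediate
6 | diethyl (3aR,7aS)-6-methyl-3a,4,5,7a-tetrahydro-1-benzofuran-2-yl phosphate | C1=C(OP(=O)(OCC)OCC)O[C@@H]2C=C(C)CC[C@H]12 | intermediate
7 | diethyl [(3R,3aS,7aR)-6-methyl-2-oxo-2,3,3a,4,5,7a-hexahydro-1-benzofuran-3-yl]phosphonate | CCOP(=O)(OCC)[C@H]1C(=O)O[C@@H]2C=C(C)CC[C@H]12 | intermediate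
8 | diethyl [(3R,3aS,7aR)-6-methyl-2,5-dioxo-2,3,3a,4,5,7a-hexahydro-1-benzofuran-3-yl]phosphonate | CCOP(=O)(OCC)[C@H]1C(=O)O[C@@H]2C=C(C)C(=O)C[C@H]12 | intermediate
9 | diethyl [(3R,3aS,6S,7aR)-6-methyl-2,5-dioxooctahydro-1-benzofuran-3-yl]phosphonate | CCOP(=O)(OCC)[C@H]1C(=O)O[C@@H]2C[C@H](C)C(=O)C[C@H]12 | intermediate
10 | diethyl [(3R,3aS,7S,8aR)-7-methyl-2,6-dioxo-5-(trimethylsilyl)octahydro-2H-cyclohepta[b]furan-3-yl]phosphonate (mixture at C5) | CCOP(=O)(OCC)[C@H]1C(=O)O[C@@H]2C[C@H](C)C(=O)C([Si](C)(C)C)C[C@H]12 | intermediate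
11 | diethyl [(3R,3aS,7S,8aR)-7-methyl-2-oxo-6-[(trimethylsilyl)oxy]-3,3a,4,7,8,8a-hexahydro-2H-cyclohepta[b]furan-3-yl]phosphonate | CCOP(=O)(OCC)[C@H]1C(=O)O[C@@H]2C[C@H](C)C(O[Si](C)(C)C)=CC[C@H]12 | intermediate
12 | methyl 2-[(1S,2R)-2-hydroxy-4-methylcyclohex-3-en-1-yl]acetate | COC(=O)C[C@@H]1CCC(C)=C[C@@H]1O | intermediate
13 | (3aS,7aR)-6-methyl-3a,4,5,7a-tetrahydro-1-benzofuran-2(3H)-one | C1C(=O)O[C@H]2C=C(C)CC[C@@H]12 | intermediate
14 | diethyl (3aS,7aR)-6-methyl-3a,4,5,7a-tetrahydro-1-benzofuran-2-yl phosphate | C1=C(OP(=O)(OCC)OCC)O[C@H]2C=C(C)CC[C@@H]12 | intermediate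
15 | diethyl [(3S,3aR,7aS)-6-methyl-2-oxo-2,3,3a,4,5,7a-hexahydro-1-benzofuran-3-yl]phosphonate | CCOP(=O)(OCC)[C@@H]1C(=O)O[C@H]2C=C(C)CC[C@@H]12 | intermediate
16 | diethyl [(3S,3aR,7aS)-6-methyl-2,5-dioxo-2,3,3a,4,5,7a-hexahydro-1-benzofuran-3-yl]phosphonate | CCOP(=O)(OCC)[C@@H]1C(=O)O[C@H]2C=C(C)C(=O)C[C@@H]12 | intermediate
17 | diethyl [(3S,3aR,6R,7aS)-6-methyl-2,5-dioxooctahydro-1-benzofuran-3-yl]phosphonate | CCOP(=O)(OCC)[C@@H]1C(=O)O[C@H]2C[C@@H](C)C(=O)C[C@@H]12 | intermediate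
18 | diethyl [(3S,3aR,7R,8aS)-7-methyl-2,6-dioxo-5-(trimethylsilyl)octahydro-2H-cyclohepta[b]furan-3-yl]phosphonate (mixture at C5) | CCOP(=O)(OCC)[C@@H]1C(=O)O[C@H]2C[C@@H](C)C(=O)C([Si](C)(C)C)C[C@@H]12 | intermediate
19 | diethyl [(3S,3aR,7R,8aS)-7-methyl-2-oxo-6-[(trimethylsilyl)oxy]-3,3a,4,7,8,8a-hexahydro-2H-cyclohepta[b]furan-3-yl]phosphonate | CCOP(=O)(OCC)[C@@H]1C(=O)O[C@H]2C[C@@H](C)C(O[Si](C)(C)C)=CC[C@@H]12 | intermediate
20 | (3S,3aR,7R,8aS)-3-(diethoxyphosphoryl)-7-methyl-2-oxo-3,3a,4,7,8,8a-hexahydro-2H-cyclohepta[b]furan-6-yl trifluoromethanesulfonate | CCOP(=O)(OCC)[C@@H]1C(=O)O[C@H]2C[C@@H](C)C(OS(=O)(=O)C(F)(F)F)=CC[C@@H]12 | intermediate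
21 | 2-methyl-2-vinyl-1,3-dioxolane | CC1(C=C)OCCO1 | starting material
22 | 9-[2-(2-methyl-1,3-dioxolan-2-yl)ethyl]-9-borabicyclo[3.3.1]nonane | CC1(CCB2C3CCCC2CCC3)OCCO1 | intermediate
23 | diethyl {(3S,3aR,7R,8aS)-7-methyl-6-[2-(2-methyl-1,3-dioxolan-2-yl)ethyl]-2-oxo-3,3a,4,7,8,8a-hexahydro-2H-cyclohepta[b]furan-3-yl}phosphonate | CCOP(=O)(OCC)[C@@H]1C(=O)O[C@H]2C[C@@H](C)C(CCC3(C)OCCO3)=CC[C@@H]12 | intermediate
24 | diethyl [(3S,3aR,7R,8aS)-7-methyl-2-oxo-6-(3-oxobutyl)-3,3a,4,7,8,8a-hexahydro-2H-cyclohepta[b]furan-3-yl]phosphonate | CCOP(=O)(OCC)[C@@H]1C(=O)O[C@H]2C[C@@H](C)C(CCC(C)=O)=CC[C@@H]12 | intermediate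
25 | (3aS,7R,8aS)-7-methyl-3-methylidene-6-(3-oxobutyl)-3,3a,4,7,8,8a-hexahydro-2H-cyclohepta[b]furan-2-one | C=C1C(=O)O[C@H]2C[C@@H](C)C(CCC(C)=O)=CC[C@@H]12 | intermediate
26 | nitromethane | C[N+](=O)[O-] | starting material
27 | methylglyoxal (2-oxopropanal) | CC(=O)C=O | starting material
28 | 3-hydroxy-4-nitrobutan-2-one (racemic) | CC(=O)C(O)C[N+](=O)[O-] | intermediate
29 | 1-nitro-3-oxobutan-2-yl methanesulfonate (racemic) | CC(=O)C(OS(C)(=O)=O)C[N+](=O)[O-] | intermediate
30 | (E)-4-nitrobut-3-en-2-one | CC(=O)/C=C/[N+](=O)[O-] | intermediate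
31 | Mukaiyama–Michael adduct: upper (3R,3aS,5R,7S,8aR)-7-methyl-2,6-dioxooctahydro-2H-cyclohepta[b]furan-3-ylphosphonate (diethyl ester) joined at C5 through C13′H2 to C11′ of the lower unit, whose lactone is its trimethylsilyl ketene acetal (C11′=C12′(OSiMe3)) | CCOP(=O)(OCC)[C@H]1C(=O)O[C@@H]2C[C@H](C)C(=O)[C@@H](CC3=C(O[Si](C)(C)C)O[C@H]4C[C@@H](C)C(CCC(C)=O)=CC[C@@H]34)C[C@H]12 | intermediate
32 | as 31 with the lower lactone restored and C11′ (R) quaternary, bearing on its convex face C3H(COCH3)–C2H=N(O)OSiMe3 (trimethylsilyl nitronate; mixture at C3) | CCOP(=O)(OCC)[C@H]1C(=O)O[C@@H]2C[C@H](C)C(=O)[C@@H](C[C@@]3(C(C(C)=O)C=[N+]([O-])O[Si](C)(C)C)C(=O)O[C@H]4C[C@@H](C)C(CCC(C)=O)=CC[C@@H]34)C[C@H]12 | intermediate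
33 | ring-C-closed nitro alcohol: C2 bonded to C1, (1S)-OH cis to H5, C2–NO2 and C3–COCH3 (mixture at C2 and C3), upper phosphonate intact | CCOP(=O)(OCC)[C@H]1C(=O)O[C@@H]2C[C@H](C)[C@@]3(O)C([N+](=O)[O-])C(C(C)=O)[C@]4(C[C@H]3C[C@H]12)C(=O)O[C@H]1C[C@@H](C)C(CCC(C)=O)=CC[C@H]14 | intermediate
34 | phosphonate precursor of the target: the target with H and P(O)(OEt)2 (convex face) on upper C11 in place of =CH2 | CCOP(=O)(OCC)[C@H]1C(=O)O[C@@H]2C[C@H](C)[C@@]3(O)C=C(C(C)=O)[C@]4(C[C@H]3C[C@H]12)C(=O)O[C@H]1C[C@@H](C)C(CCC(C)=O)=CC[C@H]14 | intermediate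
35 | CNP0195550.3: spiro-linked dimer with (1S,5R,7R,8R,10S) upper 1-hydroxy cis-lactone unit, 3-acetylcyclohex-2-ene ring C, and (7′S,8′S,10′R,11′R) lower spiro cis-lactone unit carrying the 3-oxobutyl chain | C=C1C(=O)O[C@@H]2C[C@H](C)[C@@]3(O)C=C(C(C)=O)[C@]4(C[C@H]3C[C@H]12)C(=O)O[C@H]1C[C@@H](C)C(CCC(C)=O)=CC[C@H]14 | target

**Step count and risks**
Total step count: 18. Longest linear sequence: 11 steps (1, 7, 8, 9, 10, 11, 12, 13, 14, 17, 18).

Steps most likely to fail:

Step 17 (the proposed union). The silyl ketene acetal may be protonated before it meets the nitroenone, nitrite may be lost before ring closure, or the C1/C5 sense may be wrong. The fallback uses known reactions, sets out from 11 and comes back at 35. CsF/PhNTf2 converts 11 into the upper enol triflate F5. A Heck reaction with methyl vinyl ketone (Pd(OAc)2, PPh3, Et3N, DMF, 70 °C) gives the upper dienone F6. Heating F6 with 25 (toluene, 110 °C) gives the endo Diels–Alder adduct F7; the phosphonate keeps the diene partner from adding to itself. K2CO3 and aqueous formaldehyde then give the bis(α-methylene lactone) adduct F8. DBU under O2 oxygenates the C3 dienolate at C1 to the C1 hydroperoxide F9, and PPh3 reduces F9 to 35.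

Step 2 (and its mirror-image twin, step 7). Racemisation of the α′-centre may be slower than reduction, or the cis/enantio-selectivity of the enone reduction may be low. The fallback sets out from 3 and comes back at 5 and 13. LiBH(s-Bu)3 (THF, −78 °C) reduces both enantiomers anti to the side chain. The racemic cis-hydroxy esters (4 together with 12) lactonise on acidic work-up. The racemic lactone is then split on a chiral stationary phase into 5 and 13, so one run feeds both halves. This fallback makes no new compound, F0.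

Step 6 (and its mirror-image twin, step 11). The Lewis-basic phosphonate may slow the scandium catalyst, or the CH(CH3) carbon may migrate in part. The fallback sets out from 9 and comes back at 11. BF3·OEt2-promoted homologation with tert-butyl diazoacetate gives the β-keto tert-butyl ester F1. CF3CO2H followed by gentle warming removes the ester group and gives the cycloheptanone F2. Kinetic enolisation with LiN(SiMe3)2 (2.2 equiv) and Me3SiCl returns to 11. In the mirror-image series the same sequence sets out from 17, passes through the mirror-image β-keto tert-butyl ester F3 and the mirror-image cycloheptanone F4, and comes back at 19.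

**Further compounds**
F0 | step 2 | none | none
F1 | step 6 | diethyl [(3R,3aS,7S,8aR)-5-(tert-butoxycarbonyl)-7-methyl-2,6-dioxooctahydro-2H-cyclohepta[b]furan-3-yl]phosphonate (mixture at C5) | CCOP(=O)(OCC)[C@H]1C(=O)O[C@@H]2C[C@H](C)C(=O)C(C(=O)OC(C)(C)C)C[C@H]12
F2 | step 6 | diethyl [(3R,3aS,7S,8aR)-7-methyl-2,6-dioxooctahydro-2H-cyclohepta[b]furan-3-yl]phosphonate | CCOP(=O)(OCC)[C@H]1C(=O)O[C@@H]2C[C@H](C)C(=O)CC[C@H]12
F3 | step 6 | diethyl [(3S,3aR,7R,8aS)-5-(tert-butoxycarbonyl)-7-methyl-2,6-dioxooctahydro-2H-cyclohepta[b]furan-3-yl]phosphonate (mixture at C5) | CCOP(=O)(OCC)[C@@H]1C(=O)O[C@H]2C[C@@H](C)C(=O)C(C(=O)OC(C)(C)C)C[C@@H]12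
F4 | step 6 | diethyl [(3S,3aR,7R,8aS)-7-methyl-2,6-dioxooctahydro-2H-cyclohepta[b]furan-3-yl]phosphonate | CCOP(=O)(OCC)[C@@H]1C(=O)O[C@H]2C[C@@H](C)C(=O)CC[C@@H]12
F5 | step 17 | (3R,3aS,7S,8aR)-3-(diethoxyphosphoryl)-7-methyl-2-oxo-3,3a,4,7,8,8a-hexahydro-2H-cyclohepta[b]furan-6-yl trifluoromethanesulfonate | CCOP(=O)(OCC)[C@H]1C(=O)O[C@@H]2C[C@H](C)C(OS(=O)(=O)C(F)(F)F)=CC[C@H]12
F6 | step 17 | diethyl {(3R,3aS,7S,8aR)-7-methyl-2-oxo-6-[(1E)-3-oxobut-1-en-1-yl]-3,3a,4,7,8,8a-hexahydro-2H-cyclohepta[b]furan-3-yl}phosphonate | CCOP(=O)(OCC)[C@H]1C(=O)O[C@@H]2C[C@H](C)C(/C=C/C(C)=O)=CC[C@H]12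
F7 | step 17 | endo Diels–Alder adduct of F6 and 25 (C1=C2 alkene, C3–H with acetyl, upper phosphonate) | CCOP(=O)(OCC)[C@H]1C(=O)O[C@@H]2C[C@H](C)C3=C[C@@H](C(C)=O)[C@]4(C[C@H]3C[C@H]12)C(=O)O[C@H]1C[C@@H](C)C(CCC(C)=O)=CC[C@H]14
F8 | step 17 | adduct F7 with the upper α-methylene lactone in place of the phosphonate | C=C1C(=O)O[C@@H]2C[C@H](C)C3=C[C@@H](C(C)=O)[C@]4(C[C@H]3C[C@H]12)C(=O)O[C@H]1C[C@@H](C)C(CCC(C)=O)=CC[C@H]14
F9 | step 17 | C1 hydroperoxide of the target | C=C1C(=O)O[C@@H]2C[C@H](C)[C@@]3(OO)C=C(C(C)=O)[C@]4(C[C@H]3C[C@H]12)C(=O)O[C@H]1C[C@@H](C)C(CCC(C)=O)=CC[C@H]14
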